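**Retrosynthetic overview**
1. The target is the erythro-(7″R,8″S)-guaiacylglycerol 8″-O-4 ether of an endo-aryl bicyclic lactone (7R,8R,8′R; H-7, H-8 and H-8′ all cis).
2. The side chain goes on last. C7″–C8″ comes from an auxiliary-controlled anti-aldol with vanillin, the ether from O-alkylation of the free phenol, and C9″ from imide reduction. This leads back to the endo phenolic lactone.
3. The endo lactone comes from the exo lactone by opening and re-closing the THF ring through its p-quinone methide, which changes only C7. The absolute series is picked at the exo lactone by resolution.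
4. The exo lactone comes from syringaresinol by oxidative Cα–aryl cleavage: one syringyl ring is burnt off as 2,6-dimethoxybenzoquinone and C7′ becomes the lactone C=O. Syringaresinol comes from 2 × sinapyl alcohol by 8–8′ phenoxyl coupling, and both events run in one flask.
5. Ring order: both oxacycles form together from the bis-quinone methide. One is then oxidised to the γ-lactone. The aryl-bearing THF ring is re-formed once under thermodynamic control.

Assumption: the SMILES is read literally (aryl endo, 7R,8R,8′R; side chain erythro, 7″R,8″S); lignan numbering: C7–C9 = retained sinapyl unit, C7′–C9′ = second unit (C7′ = lactone C=O), C7″–C9″ = guaiacylglycerol chain.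

**Step 1**
Reactants: 1 sinapyl alcohol (2 equiv)
Product: 5 rac-exo-lactone [rel-(7S,8R,8′R)-6-(4-hydroxy-3,5-dimethoxyphenyl)-3,7-dioxabicyclo[3.3.0]octan-2-one; aryl exo], via bis-quinone methide 2 (not isolated), via rac-syringaresinol 3 (not isolated), via 7′-hemiketal 4 (not isolated)
Conditions: Trametes versicolor laccase (cat.), O2 (1 atm), NaOAc buffer pH 5/MeCN 2:1, 25 °C, 2 h; second laccase charge, 35 °C, HPLC control, stop at ca. 60 % conversion of 3 (3 recovered, resubmitted)
Reagents that add atoms: water, O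
Why: Proposed new method: laccase/O2 makes the sinapyl phenoxyl radical, whose 8–8′ radical–radical coupling gives the threo bis-quinone methide 2, which closes twice by 5-exo oxa-1,6-addition of each γ-OH from the A(1,3)-minimised rotamer (sets H-8/H-8′ cis and both aryls exo, racemic); further turnover on one syringyl phenol of 3 gives the 7′-alkoxy quinone methide, its hydrate 4 and, after oxidation and water attack at C-1′, Cα–aryl fragmentation to the lactone plus 2,6-dimethoxybenzoquinone; the closest known reaction types are the laccase dehydrodimerisation of sinapyl alcohol to syringaresinol and the phenol-oxidase alkyl–aryl cleavage of syringyl lignin units, here run in one flask and stopped at mono-cleavage.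

**Step 2**
Reactants: 5 rac-exo-lactone
Product: 6 (7S,8R,8′R)-exo-lactone
Conditions: preparative chiral SFC, cellulose tris(3,5-dimethylphenylcarbamate) phase, CO2/MeOH 75:25, 35 °C; configuration checked by ECD
Reagents that add atoms: none
Why: Chromatographic resolution of enantiomers on a polysaccharide phase, routine for furofuran-type lignans, makes no bond and selects the 8R,8′R series, which fixes the absolute configuration of C-8 and C-8′.

**Step 3**
Reactants: 6 (7S,8R,8′R)-exo-lactone
Product: 8 (7R,8R,8′R)-endo-lactone (H-7/H-8/H-8′ all cis), via ring-opened p-quinone methide 7 (not isolated)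
Conditions: TsOH·H2O (5 mol %), EtOAc, 50 °C, to equilibrium; SiO2 separation, 6 recycled
Reagents that add atoms: none
Why: Acid-catalysed benzylic epimerisation of furofuran lignans (sesamin/asarinin type): protonation of the ring oxygen opens the THF ring to the O-protonated form of 7, and re-closure by the 9′-OH on either face equilibrates C-7 only (C-8 and C-8′ untouched), giving about 2:1 exo:endo, from which the 7R endo isomer is separated and the exo isomer is fed back.

**Step 4**
Reactants: 8 (7R,8R,8′R)-endo-lactone; 9 (S)-4-benzyl-3-(chloroacetyl)oxazolidin-2-one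
Product: 10 aryloxyacetyl imide of 8
Conditions: K2CO3 (1.5 equiv), DMF, 40 °C
Reagents that add atoms: none
Why: Williamson ether synthesis (SN2): the hindered 2,6-dimethoxyphenoxide attacks the activated α-chloro carbon rather than the imide carbonyl, carbonate at 40 °C is too mild to open the benzylic ether, and once O-4 is alkylated the quinone methide path is closed, so C-7 is locked.

**Step 5**
Reactants: 10 aryloxyacetyl imide; 11 vanillin
Product: 14 anti-aldol imide (free 7″-OH and phenol), via O-TMS-vanillin 12 (not isolated), via bis-TMS anti-aldol 13 (not isolated)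
Conditions: MgCl2 (20 mol %), Et3N (4 equiv), TMSCl (3 equiv), EtOAc, 23 °C, 24 h; then AcOH/THF/H2O 3:1:1, 23 °C, 1 h
Reagents that add atoms: none
Why: Evans magnesium-halide-catalysed direct anti-aldol (soft enolisation, turnover by O-silylation), extended here to an aryloxyacetyl imide: the Mg-chelated (Z)-enolate of the (S)-benzyl imide reacts on the face away from the benzyl group (sets C-8″) with vanillin silylated in situ, through the anti-selective transition state favoured for aromatic aldehydes (sets C-7″, erythro), and mild AcOH then strips both TMS groups without ionising the p-hydroxybenzylic alcohol.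

**Step 6**
Reactants: 14 anti-aldol imide
Product: 15 target CNP0398772.1
Conditions: NaBH4 (4 equiv), THF/H2O 4:1, 0 °C, 2 h; AcOH to pH 5
Reagents that add atoms: none
Why: Reductive removal of the auxiliary by chemoselective borohydride reduction of the N-acyloxazolidinone: the imide carbonyl is far more electrophilic than the γ-lactone at 0 °C, so C-9″ becomes CH2OH, the oxazolidinone is released intact and no stereocenter is touched.

**Compound list**
1 | sinapyl alcohol, (E)-4-(3-hydroxyprop-1-enyl)-2,6-dimethoxyphenol | COc1cc(/C=C/CO)cc(OC)c1O | starting material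
2 | 8,8′-coupled bis-p-quinone methide, rel-(8R,8′R), racemic (one enantiomer drawn) | COC1=CC(=C[C@@H](CO)[C@H](CO)C=C2C=C(OC)C(=O)C(OC)=C2)C=C(OC)C1=O | intermediate
3 | rac-syringaresinol, exo,exo ((7S,8R,7′S,8′R) enantiomer drawn) | COc1cc(cc(OC)c1O)[C@@H]2[C@H]3CO[C@@H]([C@H]3CO2)c4cc(OC)c(O)c(OC)c4 | intermediate
4 | 7′-hydroxysyringaresinol, cyclic hemiketal, racemic, C-7′ unassigned | COc1cc(cc(OC)c1O)[C@@H]2[C@H]3COC(O)([C@H]3CO2)c4cc(OC)c(O)c(OC)c4 | intermediate
5 | rac-exo-lactone, rel-(7S,8R,8′R) (one enantiomer drawn) | COc1cc(cc(OC)c1O)[C@H]2OC[C@@H]3C(=O)OC[C@@H]32 | intermediate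
6 | (7S,8R,8′R)-exo-lactone = (1R,5R,6S)-6-(4-hydroxy-3,5-dimethoxyphenyl)-3,7-dioxabicyclo[3.3.0]octan-2-one | COc1cc(cc(OC)c1O)[C@H]2OC[C@@H]3C(=O)OC[C@@H]32 | intermediate
7 | ring-opened p-quinone methide, cis-3-(hydroxymethyl)-4-[(3,5-dimethoxy-4-oxocyclohexa-2,5-dienylidene)methyl]dihydrofuran-2-one | COC1=CC(=C[C@H]2COC(=O)[C@H]2CO)C=C(OC)C1=O | intermediate
8 | (7R,8R,8′R)-endo-lactone = (1R,5R,6R)-6-(4-hydroxy-3,5-dimethoxyphenyl)-3,7-dioxabicyclo[3.3.0]octan-2-one | COc1cc(cc(OC)c1O)[C@@H]2OC[C@@H]3C(=O)OC[C@@H]32 | intermediate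
9 | (S)-4-benzyl-3-(chloroacetyl)oxazolidin-2-one | O=C(CCl)N1[C@@H](Cc2ccccc2)COC1=O | starting material
10 | (S)-4-benzyl-3-(aryloxyacetyl)oxazolidin-2-one, aryl = 4-O of 8 | O=C(COc1c(OC)cc(cc1OC)[C@@H]2OC[C@@H]3C(=O)OC[C@@H]32)N4[C@@H](Cc5ccccc5)COC4=O | intermediate
11 | vanillin | COc1cc(C=O)ccc1O | starting material
12 | 3-methoxy-4-(trimethylsilyloxy)benzaldehyde | COc1cc(C=O)ccc1O[Si](C)(C)C | intermediate
13 | bis-TMS ether of the anti-aldol imide | COc1cc(ccc1O[Si](C)(C)C)[C@@H](O[Si](C)(C)C)[C@H](C(=O)N2[C@@H](Cc3ccccc3)COC2=O)Oc4c(OC)cc(cc4OC)[C@@H]5OC[C@@H]6C(=O)OC[C@@H]65 | intermediate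
14 | anti-aldol imide, (2R,3R)-2-aryloxy-3-hydroxy-3-(4-hydroxy-3-methoxyphenyl)propanoyl imide (spatially as C-8″/C-7″ of the target) | COc1cc(ccc1O)[C@@H](O)[C@H](C(=O)N2[C@@H](Cc3ccccc3)COC2=O)Oc4c(OC)cc(cc4OC)[C@@H]5OC[C@@H]6C(=O)OC[C@@H]65 | intermediate
15 | CNP0398772.1, (7R,8R,8′R,7″R,8″S) | COc1cc([C@@H](O)[C@H](CO)Oc2c(OC)cc([C@@H]3OC[C@@H]4C(=O)OC[C@@H]43)cc2OC)ccc1O | target

**Total step count:** 6. **Longest linear sequence:** 6 (1 → 5 → 6 → 8 → 10 → 14 → 15).

**Three steps most likely to fail**

**Step 1.** The enzymatic cleavage may stall at 3 or run on to double cleavage. About 30 % of 5 is expected after one recycle of 3. The fallback sets out from 1 and comes back at 5, and replaces the radical cleavage with two-electron chemistry. The laccase run is stopped after 2 h and crystalline 3 is isolated. DDQ (1.0 equiv, wet dioxane, 20 °C) abstracts the benzylic hydride para to one free phenol, and hydrolysis gives the ring-opened 7′-oxo alcohol F1. A Dakin oxidation (30 % H2O2, aq Na2CO3, 0 °C, then pH 2) moves the p-hydroxyaryl group from carbon to oxygen. The cis 9-OH then displaces the aryl ester to give 5.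

**Step 3.** The equilibrium may lie further to the exo side than the roughly 2:1 expected by analogy. Long acid exposure also risks elimination to the styrene. The fallback sets out from 6 and comes back at 8, and sets C-7 kinetically instead of thermodynamically. DDQ (1.05 equiv, CH2Cl2/H2O 18:1, 0 °C) gives the 7-hydroxy hemiketal lactone F2. Et3SiH/BF3·OEt2 (CH2Cl2, −78 °C) then ionises it to the aryl-conjugated bicyclic oxocarbenium ion. Hydride adds from the convex face, so H-7 ends cis to H-8/H-8′ and the aryl group ends endo, which is 8.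

**Step 5.** The anti selectivity and facial sense are not proven for an aryloxyacetyl imide. The fallback sets out from 8 and comes back at 15. It sets C-8″ by a syn-aldol and then inverts C-7″.
- 8 is alkylated with commercial (R)-4-benzyl-3-(chloroacetyl)oxazolidin-2-one (K2CO3, DMF) to give the (R)-imide ether F3.
- A Bu2BOTf/i-Pr2NEt boron aldol with commercial 4-(tert-butyldimethylsilyloxy)-3-methoxybenzaldehyde gives the Evans syn (threo, 7″S,8″R) adduct F4.
- Mitsunobu inversion (4-nitrobenzoic acid, DIAD, PPh3) gives the erythro 4-nitrobenzoate F5.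
- NaBH4 in THF/H2O at 0 °C removes the auxiliary to give the primary alcohol F6.
- K2CO3/MeOH at 0 °C followed by AcOH cleaves the nitrobenzoate and the aryl silyl ether, and re-closes any opened lactone, to give 15.

**Further compounds**
F1 | step 1 | ring-opened 7′-oxo alcohol, rel-(7S,8R,8′R)-2-aryl-4-aroyl-3-(hydroxymethyl)tetrahydrofuran, racemic (open form of 4) | COc1cc(cc(OC)c1O)[C@H]2OC[C@H](C(=O)c3cc(OC)c(O)c(OC)c3)[C@@H]2CO
F2 | step 3 | 7-hydroxy hemiketal lactone (8R,8′R; C-7 unassigned) | COc1cc(cc(OC)c1O)C2(O)OC[C@@H]3C(=O)OC[C@@H]32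
F3 | step 5 | (R)-imide ether, (R)-4-benzyl-3-(aryloxyacetyl)oxazolidin-2-one of 8 | O=C(COc1c(OC)cc(cc1OC)[C@@H]2OC[C@@H]3C(=O)OC[C@@H]32)N4[C@H](Cc5ccccc5)COC4=O
F4 | step 5 | Evans syn (threo) aldol adduct, 4-O-TBS | COc1cc(ccc1O[Si](C)(C)C(C)(C)C)[C@H](O)[C@H](C(=O)N2[C@H](Cc3ccccc3)COC2=O)Oc4c(OC)cc(cc4OC)[C@@H]5OC[C@@H]6C(=O)OC[C@@H]65
F5 | step 5 | erythro 7″-(4-nitrobenzoate) imide | COc1cc(ccc1O[Si](C)(C)C(C)(C)C)[C@@H](OC(=O)c2ccc(cc2)[N+](=O)[O-])[C@H](C(=O)N3[C@H](Cc4ccccc4)COC3=O)Oc5c(OC)cc(cc5OC)[C@@H]6OC[C@@H]7C(=O)OC[C@@H]76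
F6 | step 5 | erythro 7″-(4-nitrobenzoate) primary alcohol, 4-O-TBS | COc1cc(ccc1O[Si](C)(C)C(C)(C)C)[C@@H](OC(=O)c2ccc(cc2)[N+](=O)[O-])[C@H](CO)Oc3c(OC)cc(cc3OC)[C@@H]4OC[C@@H]5C(=O)OC[C@@H]54
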